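## Analysis of the target

The target 19 is a tetrasubstituted benzene: C1 carries the carboxyl group, C2 a free phenol, C4 a methyl ether and C6 a 2-oxotridecyl arm (ArCH2–CO–C11H23). C3 and C5 are unsubstituted. There is no stereocentre, so the problem is one of regiochemistry and functional-group tolerance. Three neighbouring ring positions (C6, C1, C2) are substituted, and the oxygens at C2 and C4 must end up different, one free and one methylated. The sensitive groups are the salicylic acid (it decarboxylates when heated in acid), the doubly activated benzylic CH2, and the ketone sitting next to the ortho carboxyl. That last pair closes to an enol lactone under dehydrating acid and opens Claisen-type pathways under base once the carboxyl is an ester. A free ketone one carbon away from an alkyne would also isomerise, so the ketone has to travel masked. The strategy reads the ring as C4 + C2: C2(OH)–C3–C4(OMe)–C5 is a butadiene oxygenated twice at one terminus and once at the inner carbon, while C1 with its carboxyl and C6 with its chain are the two sp carbons of a 2-alkynoate.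

## Retrosynthetic reasoning

**19 to 17.** The acid 19 is taken back to its methyl ester 17. No skeletal bond is cut. The ring-forming step delivers an ester, and a free salicylic acid would not survive the heat of that step. The forward reaction must hydrolyse a hindered, phenoxide-deactivated ester without damaging the neighbouring ketone.

**17 to 16.** The ketone of 17 is taken back to the 1,3-dithiane 16. A free ketone here would be β to an alkyne at the precursor stage and would drift to a conjugated allene. The dithiane is inert to heat, base and dilute acid, and it is also the handle by which the chain is assembled. The forward reaction needs a non-oxidising, buffered unmasking that leaves the electron-rich phenol alone.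

**16 to 9 and 13.** Ring bonds C5–C6 and C1–C2 are cut. This pair of cuts puts both ring oxygens on a four-carbon piece, the diene 13, and both carbon substituents on a two-carbon piece, the alkynoate 9. Any other pair would either separate the oxygens or leave three contiguous substituents to be introduced on a preformed ring against competing directing effects. The gain is that the two oxygens are different from the start: the silylated oxygen of 13 becomes the C2 phenol and the inner methoxy stays as the C4 ether. The forward reaction is a cycloaddition to 14, loss of the surplus methoxy group to give 15, and desilylation.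

**9 to 7 to 6.** The bond between the alkyne terminus and the ester carbon is cut, leading to the terminal alkyne 7 through its acetylide 8. The alkyne 7 is in turn the desilylated form of 6. The ester is put on last because an alkynoate would not tolerate the carbanion chemistry that builds the chain.

**6 to 3 and 4, then 3 to 1 and 2.** The bond between the dithiane carbon and the propargylic CH2 is cut. It is the only bond joining the lipid part to the alkyne, and the dithiane that masks the ketone also supplies the nucleophile 5. This leads to the dithiane 3 and the silyl-capped propargylic bromide 4. The dithiane 3 comes from the aldehyde 1 and the dithiol 2.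

**13 to 11 to 10.** The O–Si bond of 13 is cut to the dienolate 12 of the vinylogous ester 11, which is the methyl enol ether of the β-keto ester 10. Both steps are standard and start from a bulk chemical.

## Alternatives that were turned down

**Alternative 1: aryne acyl-alkylation.**
- Disconnection: the C6–CH2 bond and the C1–acyl bond are cut together. The ring arrives as 3,5-dimethoxybenzyne from 3,5-dimethoxy-2-(trimethylsilyl)phenyl trifluoromethanesulfonate A1. The side chain and a carboxyl surrogate arrive in 1,1,1-trifluoropentadecane-2,4-dione A2.
- Key step: CsF releases the aryne. The enolate of A2 adds through its central carbon at the aryne carbon remote from the flanking methoxy group. The resulting aryl anion attacks the trifluoroacetyl carbonyl, and the four-membered alkoxide fragments to 1-[3,5-dimethoxy-2-(trifluoroacetyl)phenyl]tridecan-2-one A3.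
- For: two ortho carbon–carbon bonds form in one step, the aryne methoxy group steers the regiochemistry, the ketone needs no mask, and the sequence is shorter than the chosen one.
- Against: the aryl anion can attack either carbonyl of the unsymmetrical diketone, and nothing in the substrate enforces the choice beyond electrophilicity. The strongly enolised diketone may also arylate on oxygen. The trifluoroacetyl group must then be cleaved by hydroxide next to an enolisable benzyl ketone that can condense onto it. Both oxygens are methyl ethers, so a selective demethylation at C2 is still needed.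
- Comparison: it is stronger on step count and convergence. The chosen route offers regiochemistry fixed by polarity rather than by a chemoselectivity with no handle, and it needs no demethylation.

**Alternative 2: carboxyl-directed alkyne cyclisation to the isocoumarin.**
- Disconnection: the ketone C–O bond is traced back to a carboxyl oxygen adding across an alkyne, and the aryl–alkyne bond to a Sonogashira coupling. The precursor is 2,4-dimethoxy-6-(tridec-1-yn-1-yl)benzoic acid A4.
- Key step: a cationic monovalent gold catalyst from AuCl(PPh3) and AgOTf activates the alkyne, and the carboxyl oxygen closes 6-endo-dig to 6,8-dimethoxy-3-undecyl-1H-isochromen-1-one A5. BCl3 then removes the methyl group peri to the lactone carbonyl, and KOH opens the enol lactone to the keto acid.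
- For: every step has close precedent, the oxygenated ring is bought, and the isocoumarin masks acid and ketone at once, so no separate ketone protection is needed.
- Against: the 6-endo closure competes with 5-exo closure to a five-membered lactone. An ortho-halogenated dimethoxybenzoate has to be made first. Three metals (Pd, Au, Ag) and a demethylation are required.
- Comparison: this route is probably the more predictable one and is of similar length. The chosen route offers construction of the ring from acyclic pieces with the two oxygens already different, no transition metal, and a side chain that enters as a simple aldehyde, so homologues need only another aldehyde.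

**Alternative 3: biomimetic aldol aromatisation.**
- Disconnection: ring bond C1–C6 is cut, and the ring is unrolled into the polycarbonyl chain 2,2-dimethyl-6-[2,4-dioxo-5-(2-undecyl-1,3-dioxolan-2-yl)pentyl]-4H-1,3-dioxin-4-one A6.
- Key step: Et3N enolises the chain, the dioxinone CH carbon adds to the far side-chain ketone, and mild acid dehydrates to 7-hydroxy-2,2-dimethyl-5-[(2-undecyl-1,3-dioxolan-2-yl)methyl]-4H-1,3-benzodioxin-4-one A7. Methylation of the single free phenol, hydroxide opening of the dioxinone and ketal hydrolysis would finish the synthesis.
- For: the ring closes near room temperature, the two oxygens are differentiated perfectly (one free, one locked in the heterocycle), and the carboxyl is released without a hindered ester hydrolysis.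
- Against: A6 takes several steps of dioxinone dienolate acylation. It is a labile polyketone that can also close through oxygen to pyranones. Its dioxolane must survive the acid used for dehydration.
- Comparison: on oxygen differentiation and mildness it is as good as or better than the chosen route. The chosen route is shorter and runs through stable precursors that can be distilled or chromatographed.

Key step: step 7

## Route

Assumption: 19 is taken as the open-chain keto acid as drawn; its ring–chain equilibrium with the cyclic hemiketal form is treated as a property of 19. Either geometry of the ketene acetal in 13 is acceptable, because that carbon becomes aromatic.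

Step 1
Reactants: 1 dodecanal; 2 propane-1,3-dithiol
Product: 3 2-undecyl-1,3-dithiane
Conditions: BF3·OEt2 (cat.), CH2Cl2, 0 °C to rt
Reagents that add atoms: none
Why: Lewis-acid-catalysed dithioacetalisation of an aldehyde; the six-membered dithiane forms readily and turns the aldehyde carbon into an acyl-anion equivalent for step 2.

Step 2
Reactants: 3 2-undecyl-1,3-dithiane; 4 3-bromo-1-(trimethylsilyl)prop-1-yne
Product: 6 trimethyl[3-(2-undecyl-1,3-dithian-2-yl)prop-1-yn-1-yl]silane, via 2-lithio-2-undecyl-1,3-dithiane 5 (not isolated)
Conditions: n-BuLi, THF, −30 °C, 3 h; then 4, −78 °C to rt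
Reagents that add atoms: none
Why: Corey–Seebach umpolung: n-BuLi removes the C2 proton of 3 and the soft carbanion 5 displaces the primary propargylic bromide by SN2; the silyl cap removes the acidic alkyne proton and shields the alkyne terminus from SN2' attack.

Step 3
Reactants: 6 trimethyl[3-(2-undecyl-1,3-dithian-2-yl)prop-1-yn-1-yl]silane
Product: 7 2-(prop-2-yn-1-yl)-2-undecyl-1,3-dithiane
Conditions: K2CO3 (cat.), MeOH/THF, rt
Reagents that add atoms: none
Why: Base-catalysed methanolysis of the C(sp)–Si bond (protodesilylation of an alkynylsilane); the dithiane is inert to carbonate in methanol.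

Step 4
Reactants: 7 2-(prop-2-yn-1-yl)-2-undecyl-1,3-dithiane
Product: 9 methyl 4-(2-undecyl-1,3-dithian-2-yl)but-2-ynoate, via [3-(2-undecyl-1,3-dithian-2-yl)prop-1-yn-1-yl]lithium 8 (not isolated)
Conditions: n-BuLi, THF, −78 °C; then cannulated into ClCO2Me, THF, −78 to 0 °C
Reagents that add atoms: methyl chloroformate, COC(=O)Cl
Why: Deprotonation of the terminal alkyne and C-acylation of the lithium acetylide by a chloroformate; inverse addition at low temperature keeps the acetylide from attacking the product ester.

Step 5
Reactants: 10 methyl acetoacetate
Product: 11 methyl (2E)-3-methoxybut-2-enoate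
Conditions: HC(OMe)3, conc. H2SO4 (cat.), rt; distillation
Reagents that add atoms: trimethyl orthoformate, COC(OC)OC
Why: Acid-catalysed ketalisation of the ketone by the orthoester, followed by loss of methanol, gives the conjugated β-methoxy enoate (enol ether formation); the E isomer is the thermodynamic product and its geometry disappears in step 6.

Step 6
Reactants: 11 methyl (2E)-3-methoxybut-2-enoate
Product: 13 (1E)-1,3-dimethoxy-1-(trimethylsilyloxy)buta-1,3-diene, via lithium 1,3-dimethoxybuta-1,3-dien-1-olate 12 (not isolated)
Conditions: LiN(i-Pr)2 (LDA, commercial solution), THF, −78 °C; then Me3SiCl, −78 °C to rt; filtration under Ar, bulb-to-bulb distillation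
Reagents that add atoms: chlorotrimethylsilane, C[Si](C)(C)Cl
Why: Kinetic γ-deprotonation of the vinylogous ester gives the extended lithium dienolate, which the hard silyl chloride traps on oxygen (O-silylation of an ester dienolate to a silyl ketene acetal).

Step 7
Reactants: 9 methyl 4-(2-undecyl-1,3-dithian-2-yl)but-2-ynoate; 13 (1E)-1,3-dimethoxy-1-(trimethylsilyloxy)buta-1,3-diene
Product: 16 methyl 2-hydroxy-4-methoxy-6-[(2-undecyl-1,3-dithian-2-yl)methyl]benzoate, via cyclohexa-1,4-diene cycloadduct 14 (not isolated), via aryl trimethylsilyl ether 15 (not isolated)
Conditions: 13 (3 equiv), xylene (minimum volume), 135 °C, sealed tube, Ar; then 1 M HCl, THF, rt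
Reagents that add atoms: none
Why: This is a normal-demand Diels–Alder reaction between the HOMO of the trioxygenated diene and the LUMO of the alkynoate, concerted but asynchronous, with the C5–C6 bond leading and the C1–C2 bond following. The closest known reaction type is the benzannulation of 1-alkoxy-1-silyloxy-3-alkoxybutadienes with acetylenic esters to 4-alkoxysalicylates; β-alkyl alkynoates are within that class but need more heat than propiolates. The single six-membered carbocycle is closed in one intermolecular suprafacial (4+2) event that forms both ring bonds, giving 14. Adduct 14 then loses methanol by 1,4-elimination from its ketal carbon to give the arene 15, and dilute acid cleaves the aryl O–Si bond to the phenol 16. No stereocentre survives; the ketal carbon of 14 is transient and racemic. The step needs regioselectivity, which the substrates supply: the unsubstituted CH2 terminus of 13 has the largest HOMO coefficient and pairs with the β-carbon of 9, which has the largest LUMO coefficient, so the ketene acetal carbon ends up next to the ester carbon. It also needs the right oxygen to leave, and this follows because the methoxy group can only leave with its oxygen while the silyl group is removed at silicon, so the silylated oxygen stays on the ring as the phenol. The dithiane keeps the propargylic CH2 from isomerising and sits one carbon away from the reacting β-carbon.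

Step 8
Reactants: 16 methyl 2-hydroxy-4-methoxy-6-[(2-undecyl-1,3-dithian-2-yl)methyl]benzoate
Product: 17 methyl 2-hydroxy-4-methoxy-6-(2-oxotridecyl)benzoate
Conditions: MeI (excess), CaCO3, MeCN/H2O (4:1), 45 °C
Reagents that add atoms: water, O
Why: Alkylative dethioketalisation: S-methylation gives a sulfonium ion that opens to a thionium ion, water adds and the hemithioketal collapses to the ketone; CaCO3 buffers the HI so the new keto ester does not lactonise, and the non-oxidising reagent spares the electron-rich phenol.

Step 9
Reactants: 17 methyl 2-hydroxy-4-methoxy-6-(2-oxotridecyl)benzoate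
Product: 19 2-hydroxy-4-methoxy-6-(2-oxotridecyl)benzoic acid, via dipotassium 4-methoxy-2-oxido-6-(2-oxotridecyl)benzoate 18 (not isolated)
Conditions: KOH, MeOH/H2O, 50 °C; then 1 M HCl, 0 °C, to pH 3, extraction into EtOAc without warming
Reagents that add atoms: potassium hydroxide, [K+].[OH-]
Why: Saponification of the methyl ester; direct attack is slowed by the ortho phenoxide and the two flanking substituents, but the enolate oxygen of the neighbouring ketone can relay the acyl group intramolecularly and hydroxide reopens that relay to the same keto carboxylate 18, which cold acidification converts to the acid without dehydration.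

## Compound list

1 | dodecanal | CCCCCCCCCCCC=O | starting material
2 | propane-1,3-dithiol | SCCCS | starting material
3 | 2-undecyl-1,3-dithiane | CCCCCCCCCCCC1SCCCS1 | intermediate
4 | 3-bromo-1-(trimethylsilyl)prop-1-yne | C[Si](C)(C)C#CCBr | starting material
5 | 2-lithio-2-undecyl-1,3-dithiane | [Li]C1(CCCCCCCCCCC)SCCCS1 | intermediate
6 | trimethyl[3-(2-undecyl-1,3-dithian-2-yl)prop-1-yn-1-yl]silane | CCCCCCCCCCCC1(CC#C[Si](C)(C)C)SCCCS1 | intermediate
7 | 2-(prop-2-yn-1-yl)-2-undecyl-1,3-dithiane | CCCCCCCCCCCC1(CC#C)SCCCS1 | intermediate
8 | [3-(2-undecyl-1,3-dithian-2-yl)prop-1-yn-1-yl]lithium | [Li]C#CCC1(CCCCCCCCCCC)SCCCS1 | intermediate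
9 | methyl 4-(2-undecyl-1,3-dithian-2-yl)but-2-ynoate | CCCCCCCCCCCC1(CC#CC(=O)OC)SCCCS1 | intermediate
10 | methyl acetoacetate | COC(=O)CC(C)=O | starting material
11 | methyl (2E)-3-methoxybut-2-enoate | CO/C(C)=C/C(=O)OC | intermediate
12 | lithium 1,3-dimethoxybuta-1,3-dien-1-olate | C=C(OC)C=C(OC)O[Li] | intermediate
13 | (1E)-1,3-dimethoxy-1-(trimethylsilyloxy)buta-1,3-diene | C=C(OC)/C=C(\OC)O[Si](C)(C)C | intermediate
14 | methyl 4,6-dimethoxy-6-(trimethylsilyloxy)-2-[(2-undecyl-1,3-dithian-2-yl)methyl]cyclohexa-1,4-diene-1-carboxylate (racemic) | COC(=O)C1=C(CC2(CCCCCCCCCCC)SCCCS2)CC(OC)=CC1(OC)O[Si](C)(C)C | intermediate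
15 | methyl 4-methoxy-2-(trimethylsilyloxy)-6-[(2-undecyl-1,3-dithian-2-yl)methyl]benzoate | CCCCCCCCCCCC1(Cc2cc(OC)cc(O[Si](C)(C)C)c2C(=O)OC)SCCCS1 | intermediate
16 | methyl 2-hydroxy-4-methoxy-6-[(2-undecyl-1,3-dithian-2-yl)methyl]benzoate | CCCCCCCCCCCC1(Cc2cc(OC)cc(O)c2C(=O)OC)SCCCS1 | intermediate
17 | methyl 2-hydroxy-4-methoxy-6-(2-oxotridecyl)benzoate | CCCCCCCCCCCC(=O)Cc1cc(OC)cc(O)c1C(=O)OC | intermediate
18 | dipotassium 4-methoxy-2-oxido-6-(2-oxotridecyl)benzoate | CCCCCCCCCCCC(=O)Cc1cc(OC)cc([O-])c1C(=O)[O-].[K+].[K+] | intermediate
19 | 2-hydroxy-4-methoxy-6-(2-oxotridecyl)benzoic acid | CCCCCCCCCCCC(=O)Cc1cc(OC)cc(O)c1C(=O)O | target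

## Step count and least certain steps

Total: 9 steps. Longest linear sequence: 7 steps (steps 1, 2, 3, 4, 7, 8, 9 from dodecanal 1). The diene branch (steps 5 and 6) joins at step 7.

**Step 7 (key step).** The most likely failure is a cycloaddition too slow to compete with decay of the diene. The β-carbon of 9 carries an alkyl group with a fully substituted carbon one atom further out, which lowers the dienophile's reactivity. The temperature needed then approaches the range where 13 is lost by oxygen-to-carbon silyl migration, by hydrolysis through traces of moisture, or by oligomerisation. Traces of amine from step 6 could also trigger prototropic isomerisation of the alkynoate.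
Fallback: raise the reactivity of the dienophile instead of the temperature. It sets out from 7. Its acetylide 8 is quenched with DMF and a buffered aqueous work-up to give 4-(2-undecyl-1,3-dithian-2-yl)but-2-ynal F1. The aldehyde activates the triple bond far more strongly, so cycloaddition with 13 should proceed in toluene at 60 to 80 °C without Lewis acid, and acid work-up should give 2-hydroxy-4-methoxy-6-[(2-undecyl-1,3-dithian-2-yl)methyl]benzaldehyde F2. MeI and CaCO3 in aqueous MeCN unmask the ketone to 2-hydroxy-4-methoxy-6-(2-oxotridecyl)benzaldehyde F3. Pinnick oxidation (NaClO2, NaH2PO4, excess 2-methylbut-2-ene, t-BuOH/H2O) then returns to the route at 19.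

**Step 9.** Three processes threaten it. The methylene enolate on the far side of the ketone can attack the ester carbon in a Claisen-type ring closure that ends in a second aromatic ring. Acidification can go on to cyclodehydration to the enol lactone. Warming the free acid can cause decarboxylation.
Fallback: avoid base at the end altogether. It sets out from 7. Acetylide 8 is trapped with benzyl chloroformate to give benzyl 4-(2-undecyl-1,3-dithian-2-yl)but-2-ynoate F4. The cycloaddition with 13 under the conditions of step 7 gives benzyl 2-hydroxy-4-methoxy-6-[(2-undecyl-1,3-dithian-2-yl)methyl]benzoate F5. MeI and CaCO3 give benzyl 2-hydroxy-4-methoxy-6-(2-oxotridecyl)benzoate F6, now free of sulfur. Hydrogenolysis (H2, Pd/C, EtOAc, rt) cleaves the benzyl ester under neutral conditions and returns to the route at 19.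

**Step 8.** S-alkylation of the fully substituted dithiane may be slow. Long exposure to MeI then invites O-methylation of the phenol, and the acid released can promote lactonisation of the freed keto ester.
Fallback: switch from alkylative to oxidative unmasking with the phenol protected. It sets out from 16. Acetylation (Ac2O, pyridine) gives methyl 2-acetoxy-4-methoxy-6-[(2-undecyl-1,3-dithian-2-yl)methyl]benzoate F7, in which the ring is deactivated towards oxidants. PhI(OCOCF3)2 in aqueous MeCN at rt then cleaves the dithiane within minutes to methyl 2-acetoxy-4-methoxy-6-(2-oxotridecyl)benzoate F8. The aqueous KOH of step 9 removes acetate and methyl ester together and returns to the route at 19.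

**Step 2.** Metalation of a 2-alkyl dithiane is slow and may be incomplete. The carbanion may also be quenched by proton transfer from the propargylic position of 4, or may substitute with allylic transposition to an allene.
Fallback: form the same bond with reversed polarity. It sets out from 1. Barbier propargylation with 4 and Zn in THF/aqueous NH4Cl gives racemic 1-(trimethylsilyl)pentadec-1-yn-4-ol F9. Dess–Martin periodinane with NaHCO3 in CH2Cl2 oxidises it to 1-(trimethylsilyl)pentadec-1-yn-4-one F10. Immediate dithioketalisation with 2 and BF3·OEt2 at −20 °C, before the β,γ-alkynyl ketone can isomerise, returns to the route at 6.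

## Further compounds

F1 | step 7 | 4-(2-undecyl-1,3-dithian-2-yl)but-2-ynal | CCCCCCCCCCCC1(CC#CC=O)SCCCS1
F2 | step 7 | 2-hydroxy-4-methoxy-6-[(2-undecyl-1,3-dithian-2-yl)methyl]benzaldehyde | CCCCCCCCCCCC1(Cc2cc(OC)cc(O)c2C=O)SCCCS1
F3 | step 7 | 2-hydroxy-4-methoxy-6-(2-oxotridecyl)benzaldehyde | CCCCCCCCCCCC(=O)Cc1cc(OC)cc(O)c1C=O
F4 | step 9 | benzyl 4-(2-undecyl-1,3-dithian-2-yl)but-2-ynoate | CCCCCCCCCCCC1(CC#CC(=O)OCc2ccccc2)SCCCS1
F5 | step 9 | benzyl 2-hydroxy-4-methoxy-6-[(2-undecyl-1,3-dithian-2-yl)methyl]benzoate | CCCCCCCCCCCC1(Cc2cc(OC)cc(O)c2C(=O)OCc2ccccc2)SCCCS1
F6 | step 9 | benzyl 2-hydroxy-4-methoxy-6-(2-oxotridecyl)benzoate | CCCCCCCCCCCC(=O)Cc1cc(OC)cc(O)c1C(=O)OCc1ccccc1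
F7 | step 8 | methyl 2-acetoxy-4-methoxy-6-[(2-undecyl-1,3-dithian-2-yl)methyl]benzoate | CCCCCCCCCCCC1(Cc2cc(OC)cc(OC(C)=O)c2C(=O)OC)SCCCS1
F8 | step 8 | methyl 2-acetoxy-4-methoxy-6-(2-oxotridecyl)benzoate | CCCCCCCCCCCC(=O)Cc1cc(OC)cc(OC(C)=O)c1C(=O)OC
F9 | step 2 | 1-(trimethylsilyl)pentadec-1-yn-4-ol (racemic) | CCCCCCCCCCCC(O)CC#C[Si](C)(C)C
F10 | step 2 | 1-(trimethylsilyl)pentadec-1-yn-4-one | CCCCCCCCCCCC(=O)CC#C[Si](C)(C)C
A1 | alternative 1 | 3,5-dimethoxy-2-(trimethylsilyl)phenyl trifluoromethanesulfonate | COc1cc(OC)c([Si](C)(C)C)c(OS(=O)(=O)C(F)(F)F)c1
A2 | alternative 1 | 1,1,1-trifluoropentadecane-2,4-dione | CCCCCCCCCCCC(=O)CC(=O)C(F)(F)F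
A3 | alternative 1 | 1-[3,5-dimethoxy-2-(trifluoroacetyl)phenyl]tridecan-2-one | CCCCCCCCCCCC(=O)Cc1cc(OC)cc(OC)c1C(=O)C(F)(F)F
A4 | alternative 2 | 2,4-dimethoxy-6-(tridec-1-yn-1-yl)benzoic acid | CCCCCCCCCCCC#Cc1cc(OC)cc(OC)c1C(=O)O
A5 | alternative 2 | 6,8-dimethoxy-3-undecyl-1H-isochromen-1-one | CCCCCCCCCCCC1=Cc2cc(OC)cc(OC)c2C(=O)O1
A6 | alternative 3 | 2,2-dimethyl-6-[2,4-dioxo-5-(2-undecyl-1,3-dioxolan-2-yl)pentyl]-4H-1,3-dioxin-4-one | CCCCCCCCCCCC1(CC(=O)CC(=O)CC2=CC(=O)OC(C)(C)O2)OCCO1
A7 | alternative 3 | 7-hydroxy-2,2-dimethyl-5-[(2-undecyl-1,3-dioxolan-2-yl)methyl]-4H-1,3-benzodioxin-4-one | CCCCCCCCCCCC1(Cc2cc(O)cc3OC(C)(C)OC(=O)c23)OCCO1
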